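Start from the slowness of this flask: the cedar run holds 25.4% in chains at 6.00 min, while its dose was in by 30 s, much earlier, so reckon the whole dose as present from the start.

| setting | cedar | Sunday's | Tuesday's |
|---|---|---|---|
| free monomer | 1 M (fed, over 30 s) | 2.0 M (fed, over 30 s) | 2.0 M (fed, over 30 s) |
| initiator | 5.2 mM | 5.2 mM | 5.2 mM |
| impurity | 1.6 mM | 1.6 mM | 1.6 mM |
| remark | run made earlier; the fed solution adds 1.0 times the starting volume | the fed solution adds 1.0 times the starting volume | the fed solution adds 1.0 times the starting volume |
| time |  | 20 min | 5.0 min |

- cedar (time / min: monomer in chains / %, free monomer / %): 1.33: 2.0, 99.1; 2.50: 4.9, 93.2; 4.00: 13.9, 86.4; 5.00: 20.3, 81.3; 6.00: 25.4, 74.8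

(scatter of a reading: 1 percentage point)

- every charge counts on the volume at the start, and the solution that is fed holds the whole dose
- the average divides the monomer in chains by the number of chains begun, living and dead together
- the numbers in the tables scatter with a standard deviation of 1 percentage point
- the earlier runs do not show the number of chains; that part of a forecast is a guess

- which of the two ends with the longer chains by the average number of monomer units in a chain (chains begun, living or dead) ("neither" if they lie within 10%) (Sunday's / Tuesday's / neither)
- average number of monomer units in a chain (chains begun, living or dead) at the end, Sunday's
- average number of monomer units in a chain (chains begun, living or dead) at the end, Tuesday's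

Build the flask one process at a time, and treat what follows as my own reckoning. Take the main step first, growth on a fixed stock of chains, which makes free monomer fall in a pseudo-first-order way; read its constant from the last cedar readings as 0.0721 min⁻¹, a reading that carries the scatter, and let each initiator begin one chain, so that full conversion of Sunday's charge gives 385 units per chain. Add the impurity next and suppose that each impurity takes one initiator away: the length at full conversion becomes 556, the charge of free monomer over initiator minus impurity, all on the starting volume, and call this the full-conversion length. Add last that chains begin slowly, which I read from the cedar run, with its scatter, as a lag of 1.97 min, where the line through its last reading runs back to no conversion, and assume that twice the monomer brings this down to 0.985 min. By this reckoning Sunday's converts 74.6% and Tuesday's 25.1%, and since both have the same full-conversion length, multiply each conversion by it to get 414 for Sunday's and 140 for Tuesday's, so my estimate has Sunday's ending longer by more than the margin.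

The forecast also names Sunday's, but with 300 and 100, lower than my figures, and with the remark “Chains begun is a guess”.

The flask gives Sunday's, with 493 for Sunday's and 172 for Tuesday's.

    free monomer + initiator → living end + monomer in chains (k = 0.510 L mol⁻¹ min⁻¹)
    free monomer + living end → monomer in chains + living end, rate k2*[living end]*[free monomer] (k = 59.0 L mol⁻¹ min⁻¹)
    free monomer + initiator → spent initiator A (k = 0.0330 L mol⁻¹ min⁻¹)
    initiator + impurity → spent initiator B (k = 4200 L mol⁻¹ min⁻¹)

In Sunday's, with concentrations held at their charge, the step with impurity gives initiator a half-life of 0.10 min, shorter than the 0.680 min that the beginning of chains gives it on the same footing, and at 0.500 min Sunday's holds 0.481% of its impurity and 58.5% of its initiator. Sunday's read at 200 min stands at 592, above the full-conversion length of 556. Now take Sunday's flask with 0.0040 M of impurity: the full-conversion length rises to 1670, and with a third of the initiator reckoned to survive, my constant falls to 0.0240 min⁻¹, which gives a length of 611. That flask computes to 803, with 54.6% of its free monomer still unreacted.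

The readings were computed on assumed constants; the scatter is artificial.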